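The runs were computed for substances that don't exist; noise was put on by code.

The pitfall here is to lean on the earliest readings: complex with one exchanged reads 1.0% in ash and 0.8% in oak with a scatter of 1 percentage point, so the usable information lies in the last readings, at 5.00 h.

| setting | ash | oak | flask |
|---|---|---|---|
| starting complex | 0.67 M | 0.67 M | 0.67 M |
| incoming ligand | 1.34 M | 1.34 M | 1.34 M |
| leaving ligand | 0.67 M | 2.7 M | 1.34 M |
| remark | run made earlier | run made earlier |  |
| time |  |  | 6.0 h |

| run | time / h | complex with one exchanged / % | starting complex / % |
|---|---|---|---|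
| ash | 0.417 | 1.0 | 98.4 |
| ash | 0.833 | 2.7 | 95.8 |
| ash | 2.00 | 9.0 | 92.7 |
| ash | 5.00 | 14.5 | 82.8 |
| oak | 0.667 | 0.8 | 95.8 |
| oak | 1.50 | 5.4 | 94.1 |
| oak | 3.00 | 9.1 | 90.3 |
| oak | 5.00 | 13.0 | 85.3 |

(scatter of a reading: 1 percentage point)

- what was read earlier has a scatter of 1 percentage point, one standard deviation

- amount of complex with one exchanged in percent of the starting complex charged, at 40 min, 2.0 h and 6.0 h

Define the net making constant κ of a run as minus the logarithm of the share of starting complex not standing as complex with one exchanged, divided by time. This is the pseudo-first-order constant of the product curve, a fair term with incoming ligand charged at twice the starting complex. The last readings give 0.0313 h⁻¹ in ash and 0.0279 h⁻¹ in oak, so raising c(leaving ligand) takes 0.00171 M⁻¹ h⁻¹ off κ, and the line between the runs gives the flask, at c(leaving ligand) = 1.34 M, a net making constant of 0.0302 h⁻¹.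

On the top rung of the ladder stands κ itself, whose half-time of 23.0 h, reckoned as if the product rose first-order toward the whole charge, is longer than the 6.0 h of the flask. One rung lower stands the shortfall between starting complex lost and product found, 2.7 points in ash and 1.7 points in oak at 5.00 h, which is less than the product. The brake by leaving ligand, read from two last readings that differ by 1.5 points against a scatter of 1 point, comes to 0.00229 h⁻¹ in the flask, a rough reading that is less than κ. Holding κ constant, the reckoning here gives 1.99%, 5.86% and 16.6%.

The forecast, resting on “Product roughly tracks this loss”, gives 1.8%, 6.5% and 16%, above this reckoning at 2.0 h and below it at 6.0 h.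

The flask gives 2.65%, 7.18% and 16.1%.

    starting complex + incoming ligand ⇌ leaving ligand + complex with one exchanged (K = 0.760, k = 5.20 × 10⁻⁴ M⁻¹ min⁻¹)
    complex with one exchanged + incoming ligand ⇌ leaving ligand + complex with two exchanged (K = 6.50, k = 4.70 × 10⁻⁴ M⁻¹ min⁻¹)

At 6.00 h the flask makes complex with one exchanged 3.93 times faster than it uses it up, each step taken net. Read back from the flask, κ is 0.0373 h⁻¹ at 2.0 h and less, 0.0293 h⁻¹, at 6.0 h, against the 0.0302 h⁻¹ reckoned, so κ falls along the run of the flask and the reckoned value lies near the late one. With half the leaving ligand, κ rises to 0.0313 h⁻¹, which gives 17.1% at 6.0 h, and that flask stands at 17.3%.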